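The route rests on cutting the C7–C7a bond of the cyclohexane ring (octahydroindene numbering) together with C1–C2 of the cyclopentane. The tertiary carbinol C7 (CH3, OH) is γ to the acyl carbon of the side chain through C7a and C1, a 1,4-dioxygenated array that maps onto a reductive radical conjugate addition. In the key step iron-hydride HAT to a silyl enol ether makes the C7 radical (the enol CH2 becomes the C7 methyl); 6-exo addition to the enone C7a=C1 closes the cyclohexane, and the resulting enolate adds to the C2 aldehyde to close the cyclopentane. The precursor is open-chain aldehyde 25 built on quaternary C3a, already carrying C4–Br and the bromocyclohexyl ketone.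

Key step: step 18

Remark: locants follow the octahydro-1H-indene core (C1–C7a); Ca is the acetoxy-bearing carbon and C1′–C6′ are the bromocyclohexane carbons.

**Bromocyclohexyl ketone (steps 1–6)**

Step 1
Reactants: 1 5-bromo-2-methylpent-2-ene
Product: 2 6-methylhept-5-en-1-yne
Conditions: LiC≡CH·H2NCH2CH2NH2, DMSO, 10 → 23 °C
Reagents that add atoms: lithium acetylide ethylenediamine complex, [Li]C#C.NCCN
Why: SN2 alkylation of the acetylide on the primary bromide (acetylide alkylation); no stereocenter is formed.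

Step 2
Reactants: 2 6-methylhept-5-en-1-yne
Product: 3 (3R)-3-(but-3-yn-1-yl)-2,2-dimethyloxirane
Conditions: Shi ketone (D-fructose-derived, 30 mol %), Oxone, K2CO3, Bu4NHSO4, MeCN/DMM/aq. buffer pH 10.5, 0 °C
Reagents that add atoms: potassium peroxymonosulfate (Oxone), [K+].[O-]S(=O)(=O)OO
Why: Shi asymmetric epoxidation of the electron-rich trisubstituted alkene (the alkyne is inert) through the spiro dioxirane transition state should set (R) at the epoxide CH.

Step 3
Reactants: 3 (3R)-3-(but-3-yn-1-yl)-2,2-dimethyloxirane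
Product: 4 (3S)-3-bromo-2-methylhept-6-yn-2-ol
Conditions: Li2NiBr4, THF, 0 → 23 °C; aq. pH 7 buffer
Reagents that add atoms: dilithium tetrabromonickelate, [Li+].[Li+].Br[Ni-2](Br)(Br)Br
Why: soft bromide opens the epoxide by SN2 at the less substituted carbon with inversion (regioselective epoxide opening), which turns (R)-C–O into (S)-C–Br, the future C4′.

Step 4
Reactants: 4 (3S)-3-bromo-2-methylhept-6-yn-2-ol
Product: 5 (4S)-4-bromo-3,3-dimethylcyclohexan-1-one
Conditions: TfOH (1.1 equiv), (CF3)2CHOH/CH2Cl2, −40 → 0 °C; then H2O, NaHCO3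
Reagents that add atoms: water, O
Why: acid ionizes the tertiary alcohol with anchimeric assistance by the vicinal bromine, the resulting configurationally defined bromonium ion is opened at the tertiary carbon by the terminal alkyne carbon (6-endo alkyne-terminated cation–olefin cyclization) and hydration of the cyclohexenyl cation gives the ketone; the C–Br bond is not broken, so C4′ stays (S).

Step 5
Reactants: 5 (4S)-4-bromo-3,3-dimethylcyclohexan-1-one
Product: 7 1-[(1R,4S)-4-bromo-1-hydroxy-3,3-dimethylcyclohexyl]ethan-1-one, via ethoxyvinyl carbinol 6 (not isolated)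
Conditions: CH2=CHOEt, t-BuLi, THF, −78 → 0 °C; then 5, −78 °C; then 1 M HCl, THF, 23 °C
Reagents that add atoms: ethyl vinyl ether, C=COCC; water, O
Why: 1,2-addition of the acyl anion equivalent 1-ethoxyvinyllithium and enol ether hydrolysis; the axial C3′ methyl blocks axial approach, so the nucleophile should enter equatorially on the Br-equatorial chair and give the axial hydroxyl cis to bromine (C1′ R).

Step 6
Reactants: 7 1-[(1R,4S)-4-bromo-1-hydroxy-3,3-dimethylcyclohexyl]ethan-1-one
Product: 8 1-[(1R,4S)-4-bromo-1-{[tert-butyl(dimethyl)silyl]oxy}-3,3-dimethylcyclohexyl]ethan-1-one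
Conditions: TBSOTf, 2,6-lutidine, CH2Cl2, 0 → 23 °C
Reagents that add atoms: tert-butyldimethylsilyl trifluoromethanesulfonate, CC(C)(C)[Si](C)(C)OS(=O)(=O)C(F)(F)F
Why: silyl triflate silylation of the hindered tertiary α-ketol, which protects it from α-ketol rearrangement and from sulfonylation in step 14.

**Core aldehyde (steps 7–13)**

Step 7
Reactants: 9 methyl 4,4-dimethoxypentanoate
Product: 10 4,4-dimethoxypentanal
Conditions: DIBAL-H (1.05 equiv), CH2Cl2, −78 °C; Rochelle salt
Reagents that add atoms: none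
Why: low-temperature DIBAL half-reduction of the ester through the stable aluminium hemiacetal; the ketal is inert.

Step 8
Reactants: 10 4,4-dimethoxypentanal; 11 methyl 2-[bis(2,2,2-trifluoroethoxy)phosphoryl]propanoate
Product: 12 methyl (2Z)-6,6-dimethoxy-2-methylhept-2-enoate
Conditions: KHMDS, 18-crown-6, THF, −78 °C
Reagents that add atoms: none
Why: Still–Gennari olefination, whose kinetic (Z)-selectivity places the ester carbon (future C7a) cis to the chain, the geometry that the later anti addition needs.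

Step 9
Reactants: 12 methyl (2Z)-6,6-dimethoxy-2-methylhept-2-enoate
Product: 13 1-[(2Z)-6,6-dimethoxyhept-2-en-2-yl]cyclopropan-1-ol
Conditions: EtMgBr, Ti(OiPr)4, THF, 0 → 23 °C
Reagents that add atoms: ethylmagnesium bromide, CC[Mg]Br
Why: Kulinkovich cyclopropanation of the ester by the titanacyclopropane; the trisubstituted alkene is not engaged and keeps its geometry.

Step 10
Reactants: 13 1-[(2Z)-6,6-dimethoxyhept-2-en-2-yl]cyclopropan-1-ol
Product: 14 (2S)-2-[(1S)-1-bromo-4,4-dimethoxypentyl]-2-methylcyclobutan-1-one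
Conditions: NBS, (DHQD)2PHAL (10 mol %), toluene/CHCl3, −40 °C (pseudo-enantiomeric ligand if the sense requires)
Reagents that add atoms: N-bromosuccinimide, O=C1CCC(=O)N1Br
Why: catalytic asymmetric bromination/semipinacol ring expansion, in which Br+ adds to the alkene CH and a cyclopropane C–C bond migrates anti to it onto the tertiary carbon; anti addition across the (Z)-alkene fixes C3a relative to C4 and the ligand-controlled face fixes both as (S).

Step 11
Reactants: 14 (2S)-2-[(1S)-1-bromo-4,4-dimethoxypentyl]-2-methylcyclobutan-1-one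
Product: 15 {[(4S)-4-[(1S)-1-bromo-4,4-dimethoxypentyl]-4-methylcyclobut-1-en-1-yl]oxy}(trimethyl)silane
Conditions: TMSCl, LDA, THF, −78 °C (in situ quench)
Reagents that add atoms: chlorotrimethylsilane, C[Si](C)(C)Cl
Why: kinetic enolization on the only enolizable side and O-silylation (silyl enol ether formation); the quaternary center cannot epimerize.

Step 12
Reactants: 15 {[(4S)-4-[(1S)-1-bromo-4,4-dimethoxypentyl]-4-methylcyclobut-1-en-1-yl]oxy}(trimethyl)silane
Product: 18 methyl (2S,3S)-3-bromo-2-(2,2-dimethoxyethyl)-6,6-dimethoxy-2-methylheptanoate, via aldehydo acid 16 (not isolated), via aldehydo methyl ester 17 (not isolated)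
Conditions: O3, CH2Cl2/MeOH, −78 °C; Me2S; then TMSCHN2, 0 °C; then HC(OMe)3, PPTS, 23 °C
Reagents that add atoms: ozone, [O-][O+]=O; (trimethylsilyl)diazomethane, C[Si](C)(C)C=[N+]=[N-]; trimethyl orthoformate, COC(OC)OC
Why: ozonolysis of the silyl enol ether cleaves C7a–C2 to acid and aldehyde, esterification prevents pseudo-acid formation and acid-catalyzed acetalization masks the C2 aldehyde; no stereocenter is touched.

Step 13
Reactants: 18 methyl (2S,3S)-3-bromo-2-(2,2-dimethoxyethyl)-6,6-dimethoxy-2-methylheptanoate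
Product: 19 (2S,3S)-3-bromo-2-(2,2-dimethoxyethyl)-6,6-dimethoxy-2-methylheptanal
Conditions: DIBAL-H (1.1 equiv), toluene, −78 °C; Rochelle salt
Reagents that add atoms: none
Why: DIBAL half-reduction of the hindered α-quaternary ester, whose tetrahedral aluminate should persist until work-up, gives the non-enolizable aldehyde.

**Union, cascade and endgame (steps 14–21)**

Step 14
Reactants: 8 1-[(1R,4S)-4-bromo-1-{[tert-butyl(dimethyl)silyl]oxy}-3,3-dimethylcyclohexyl]ethan-1-one; 19 (2S,3S)-3-bromo-2-(2,2-dimethoxyethyl)-6,6-dimethoxy-2-methylheptanal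
Product: 22 (2E,4S,5S)-5-bromo-1-[(1R,4S)-4-bromo-1-{[tert-butyl(dimethyl)silyl]oxy}-3,3-dimethylcyclohexyl]-4-(2,2-dimethoxyethyl)-8,8-dimethoxy-4-methylnon-2-en-1-one, via aldol adduct 20 (not isolated), via mesylate 21 (not isolated)
Conditions: 8, LDA, THF, −78 °C; then 19; then MsCl, −78 → 0 °C; then DBU, 23 °C
Reagents that add atoms: none
Why: directed aldol addition of the only possible enolate of 8 to the non-enolizable aldehyde, then mesylation and E1cB elimination (aldol condensation) to the (E)-enone; the existing stereocenters are remote from the reacting atoms.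

Step 15
Reactants: 22 (2E,4S,5S)-5-bromo-1-[(1R,4S)-4-bromo-1-{[tert-butyl(dimethyl)silyl]oxy}-3,3-dimethylcyclohexyl]-4-(2,2-dimethoxyethyl)-8,8-dimethoxy-4-methylnon-2-en-1-one
Product: 23 (2E,4S,5S)-5-bromo-1-[(1R,4S)-4-bromo-1-{[tert-butyl(dimethyl)silyl]oxy}-3,3-dimethylcyclohexyl]-4-(2,2-dimethoxyethyl)-4-methylnon-2-ene-1,8-dione
Conditions: PPTS (cat.), acetone/H2O, 0 → 23 °C
Reagents that add atoms: water, O
Why: chemoselective ketal hydrolysis, since a ketone dimethyl ketal hydrolyzes far faster than an aldehyde dimethyl acetal, should free only the C7 ketone.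

Step 16
Reactants: 23 (2E,4S,5S)-5-bromo-1-[(1R,4S)-4-bromo-1-{[tert-butyl(dimethyl)silyl]oxy}-3,3-dimethylcyclohexyl]-4-(2,2-dimethoxyethyl)-4-methylnon-2-ene-1,8-dione
Product: 24 (2E,4S,5S)-5-bromo-1-[(1R,4S)-4-bromo-1-{[tert-butyl(dimethyl)silyl]oxy}-3,3-dimethylcyclohexyl]-8-{[tert-butyl(dimethyl)silyl]oxy}-4-(2,2-dimethoxyethyl)-4-methylnona-2,8-dien-1-one
Conditions: KHMDS, TBSCl, THF, −78 °C
Reagents that add atoms: tert-butylchlorodimethylsilane, CC(C)(C)[Si](C)(C)Cl
Why: kinetic deprotonation of the methyl group and O-silylation (silyl enol ether formation); the enone has no enolizable hydrogen and the acetal is inert to base.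

Step 17
Reactants: 24 (2E,4S,5S)-5-bromo-1-[(1R,4S)-4-bromo-1-{[tert-butyl(dimethyl)silyl]oxy}-3,3-dimethylcyclohexyl]-8-{[tert-butyl(dimethyl)silyl]oxy}-4-(2,2-dimethoxyethyl)-4-methylnona-2,8-dien-1-one
Product: 25 (3S,4E)-3-[(1S)-1-bromo-4-{[tert-butyl(dimethyl)silyl]oxy}pent-4-en-1-yl]-6-[(1R,4S)-4-bromo-1-{[tert-butyl(dimethyl)silyl]oxy}-3,3-dimethylcyclohexyl]-3-methyl-6-oxohex-4-enal
Conditions: TESOTf, 2,4,6-collidine, CH2Cl2, 0 °C; then H2O
Reagents that add atoms: water, O
Why: silyl triflate/collidine acetal cleavage turns the dimethyl acetal into its collidinium salt, which water converts into the aldehyde under non-acidic conditions that the silyl enol ether and the tertiary silyl ether should tolerate.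

Step 18
Reactants: 25 (3S,4E)-3-[(1S)-1-bromo-4-{[tert-butyl(dimethyl)silyl]oxy}pent-4-en-1-yl]-6-[(1R,4S)-4-bromo-1-{[tert-butyl(dimethyl)silyl]oxy}-3,3-dimethylcyclohexyl]-3-methyl-6-oxohex-4-enal
Product: 27 [(1S,2R,3aS,4S,7R,7aS)-4-bromo-7-{[tert-butyl(dimethyl)silyl]oxy}-2-hydroxy-3a,7-dimethyloctahydro-1H-inden-1-yl][(1R,4S)-4-bromo-1-{[tert-butyl(dimethyl)silyl]oxy}-3,3-dimethylcyclohexyl]methanone, via monocyclic iron enolate 26 (not isolated)
Conditions: Fe(acac)3 (30 mol %), PhSiH3, EtOH/(CH2OH)2, 23 → 40 °C; aq. NH4Cl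
Reagents that add atoms: none
Why: Iron hydride from Fe(acac)3/PhSiH3 transfers a hydrogen atom to the terminal CH2 of the silyl enol ether, so that this CH2 becomes the C7 methyl and a tertiary α-silyloxy radical forms at C7; the radical adds 6-exo-trig to C7a, the β-carbon of the enone (Giese addition), which forms C7–C7a and the cyclohexane, and the α-keto radical at C1 is reduced to iron enolate 26, which closes the cyclopentane by a 5-(enolexo)-exo-trig aldol addition to the C2 aldehyde. The closest known reaction types are the metal-hydride HAT reductive coupling of heteroatom-substituted donor olefins with enones and the HAT-initiated radical–polar crossover annulation. C7a should be set in a chair transition state with C4–Br equatorial, the C3a methyl axial and both the CH2CHO arm and the enone equatorial, which puts C1 trans to C3 and so gives the trans ring fusion, while at C7 the silyloxy group, smaller than methyl, should take the axial site syn to the axial C3a methyl and give (R). In the aldol closure the acyl group is expected on the α-face, away from the C7 silyloxy group and the angular methyl, and metal bridging of the enolate and aldehyde oxygens should place the new hydroxyl cis to it, giving (1S,2R). The step needs HAT to the electron-rich enol ether to outrun HAT to the enone, which the donor character of the enol ether and the neopentyl β-carbon of the enone should secure, and the quaternary C3a leaves no allylic hydrogen for a competing 1,5-hydrogen shift.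

Step 19
Reactants: 27 [(1S,2R,3aS,4S,7R,7aS)-4-bromo-7-{[tert-butyl(dimethyl)silyl]oxy}-2-hydroxy-3a,7-dimethyloctahydro-1H-inden-1-yl][(1R,4S)-4-bromo-1-{[tert-butyl(dimethyl)silyl]oxy}-3,3-dimethylcyclohexyl]methanone
Product: 28 (R)-[(1S,2R,3aS,4S,7R,7aS)-4-bromo-7-{[tert-butyl(dimethyl)silyl]oxy}-2-hydroxy-3a,7-dimethyloctahydro-1H-inden-1-yl][(1R,4S)-4-bromo-1-{[tert-butyl(dimethyl)silyl]oxy}-3,3-dimethylcyclohexyl]methanol
Conditions: Et2BOMe, NaBH4, THF/MeOH, −78 °C; MeOH azeotrope
Reagents that add atoms: none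
Why: Narasaka–Prasad reduction, in which external hydride attacks the boron chelate of the β-hydroxy ketone from the face of the C1–H and C2–H bonds, opposite C7a (the Felkin–Anh sense as well), should give the syn-1,3-diol and so (R) at Ca.

Step 20
Reactants: 28 (R)-[(1S,2R,3aS,4S,7R,7aS)-4-bromo-7-{[tert-butyl(dimethyl)silyl]oxy}-2-hydroxy-3a,7-dimethyloctahydro-1H-inden-1-yl][(1R,4S)-4-bromo-1-{[tert-butyl(dimethyl)silyl]oxy}-3,3-dimethylcyclohexyl]methanol
Product: 30 Ca-acetate of the C2 triethylsilyl ether of 28, via mono-TES ether 29 (not isolated)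
Conditions: TESCl, imidazole, CH2Cl2, −20 °C; then Ac2O, Et3N, DMAP, 23 → 40 °C
Reagents that add atoms: chlorotriethylsilane, CC[Si](CC)(CC)Cl; acetic anhydride, CC(=O)OC(C)=O
Why: selective silylation of the less hindered C2 hydroxyl (the Ca hydroxyl is flanked by the silyloxy-bearing quaternary C1′), then DMAP-catalyzed acylation of the remaining Ca hydroxyl; no stereocenter is touched.

Step 21
Reactants: 30 Ca-acetate of the C2 triethylsilyl ether of 28
Product: 31 (R)-[(1S,2R,3aS,4S,7R,7aS)-4-bromo-2,7-dihydroxy-3a,7-dimethyloctahydro-1H-inden-1-yl][(1R,4S)-4-bromo-1-hydroxy-3,3-dimethylcyclohexyl]methyl acetate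
Conditions: HF·pyridine, THF, 0 → 23 °C
Reagents that add atoms: none
Why: fluoride-driven global desilylation removes the triethylsilyl and both tertiary TBS ethers under mildly acidic conditions that should neither migrate the acetate nor touch the alkyl bromides.

**Compound list**

1 | 5-bromo-2-methylpent-2-ene | CC(C)=CCCBr | starting material
2 | 6-methylhept-5-en-1-yne | C#CCCC=C(C)C | intermediate
3 | (3R)-3-(but-3-yn-1-yl)-2,2-dimethyloxirane | C#CCC[C@H]1OC1(C)C | intermediate
4 | (3S)-3-bromo-2-methylhept-6-yn-2-ol | C#CCC[C@H](Br)C(C)(C)O | intermediate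
5 | (4S)-4-bromo-3,3-dimethylcyclohexan-1-one | O=C1CC[C@H](Br)C(C)(C)C1 | intermediate
6 | (1R,4S)-4-bromo-1-(1-ethoxyethenyl)-3,3-dimethylcyclohexan-1-ol (ethoxyvinyl carbinol) | CCOC(=C)[C@@]1(O)CC[C@H](Br)C(C)(C)C1 | intermediate
7 | 1-[(1R,4S)-4-bromo-1-hydroxy-3,3-dimethylcyclohexyl]ethan-1-one | CC(=O)[C@@]1(O)CC[C@H](Br)C(C)(C)C1 | intermediate
8 | 1-[(1R,4S)-4-bromo-1-{[tert-butyl(dimethyl)silyl]oxy}-3,3-dimethylcyclohexyl]ethan-1-one | CC(=O)[C@@]1(O[Si](C)(C)C(C)(C)C)CC[C@H](Br)C(C)(C)C1 | intermediate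
9 | methyl 4,4-dimethoxypentanoate | COC(=O)CCC(C)(OC)OC | starting material
10 | 4,4-dimethoxypentanal | O=CCCC(C)(OC)OC | intermediate
11 | methyl 2-[bis(2,2,2-trifluoroethoxy)phosphoryl]propanoate | COC(=O)C(C)P(=O)(OCC(F)(F)F)OCC(F)(F)F | starting material
12 | methyl (2Z)-6,6-dimethoxy-2-methylhept-2-enoate | COC(=O)/C(C)=C\CCC(C)(OC)OC | intermediate
13 | 1-[(2Z)-6,6-dimethoxyhept-2-en-2-yl]cyclopropan-1-ol | OC1(CC1)/C(C)=C\CCC(C)(OC)OC | intermediate
14 | (2S)-2-[(1S)-1-bromo-4,4-dimethoxypentyl]-2-methylcyclobutan-1-one | O=C1CC[C@]1(C)[C@@H](Br)CCC(C)(OC)OC | intermediate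
15 | {[(4S)-4-[(1S)-1-bromo-4,4-dimethoxypentyl]-4-methylcyclobut-1-en-1-yl]oxy}(trimethyl)silane | C[Si](C)(C)OC1=CC[C@]1(C)[C@@H](Br)CCC(C)(OC)OC | intermediate
16 | (2S,3S)-3-bromo-6,6-dimethoxy-2-methyl-2-(2-oxoethyl)heptanoic acid (aldehydo acid) | OC(=O)[C@](C)(CC=O)[C@@H](Br)CCC(C)(OC)OC | intermediate
17 | methyl (2S,3S)-3-bromo-6,6-dimethoxy-2-methyl-2-(2-oxoethyl)heptanoate (aldehydo methyl ester) | COC(=O)[C@](C)(CC=O)[C@@H](Br)CCC(C)(OC)OC | intermediate
18 | methyl (2S,3S)-3-bromo-2-(2,2-dimethoxyethyl)-6,6-dimethoxy-2-methylheptanoate | COC(=O)[C@](C)(CC(OC)OC)[C@@H](Br)CCC(C)(OC)OC | intermediate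
19 | (2S,3S)-3-bromo-2-(2,2-dimethoxyethyl)-6,6-dimethoxy-2-methylheptanal | O=C[C@](C)(CC(OC)OC)[C@@H](Br)CCC(C)(OC)OC | intermediate
20 | aldol adduct: 3-hydroxy-2,3-dihydro derivative of 22 (both C3 epimers, as lithium alkoxide in the flask) | O=C(CC(O)[C@](C)(CC(OC)OC)[C@@H](Br)CCC(C)(OC)OC)[C@@]1(O[Si](C)(C)C(C)(C)C)CC[C@H](Br)C(C)(C)C1 | intermediate
21 | mesylate: 3-methanesulfonate of 20 | O=C(CC(OS(C)(=O)=O)[C@](C)(CC(OC)OC)[C@@H](Br)CCC(C)(OC)OC)[C@@]1(O[Si](C)(C)C(C)(C)C)CC[C@H](Br)C(C)(C)C1 | intermediate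
22 | (2E,4S,5S)-5-bromo-1-[(1R,4S)-4-bromo-1-{[tert-butyl(dimethyl)silyl]oxy}-3,3-dimethylcyclohexyl]-4-(2,2-dimethoxyethyl)-8,8-dimethoxy-4-methylnon-2-en-1-one | O=C(/C=C/[C@](C)(CC(OC)OC)[C@@H](Br)CCC(C)(OC)OC)[C@@]1(O[Si](C)(C)C(C)(C)C)CC[C@H](Br)C(C)(C)C1 | intermediate
23 | (2E,4S,5S)-5-bromo-1-[(1R,4S)-4-bromo-1-{[tert-butyl(dimethyl)silyl]oxy}-3,3-dimethylcyclohexyl]-4-(2,2-dimethoxyethyl)-4-methylnon-2-ene-1,8-dione | O=C(/C=C/[C@](C)(CC(OC)OC)[C@@H](Br)CCC(C)=O)[C@@]1(O[Si](C)(C)C(C)(C)C)CC[C@H](Br)C(C)(C)C1 | intermediate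
24 | (2E,4S,5S)-5-bromo-1-[(1R,4S)-4-bromo-1-{[tert-butyl(dimethyl)silyl]oxy}-3,3-dimethylcyclohexyl]-8-{[tert-butyl(dimethyl)silyl]oxy}-4-(2,2-dimethoxyethyl)-4-methylnona-2,8-dien-1-one | O=C(/C=C/[C@](C)(CC(OC)OC)[C@@H](Br)CCC(=C)O[Si](C)(C)C(C)(C)C)[C@@]1(O[Si](C)(C)C(C)(C)C)CC[C@H](Br)C(C)(C)C1 | intermediate
25 | (3S,4E)-3-[(1S)-1-bromo-4-{[tert-butyl(dimethyl)silyl]oxy}pent-4-en-1-yl]-6-[(1R,4S)-4-bromo-1-{[tert-butyl(dimethyl)silyl]oxy}-3,3-dimethylcyclohexyl]-3-methyl-6-oxohex-4-enal | O=C(/C=C/[C@](C)(CC=O)[C@@H](Br)CCC(=C)O[Si](C)(C)C(C)(C)C)[C@@]1(O[Si](C)(C)C(C)(C)C)CC[C@H](Br)C(C)(C)C1 | intermediate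
26 | monocyclic iron enolate of the 6-exo adduct, drawn as the neutral enol: cyclohexane with C7(CH3)(OTBS), C4–Br, C3a(CH3)(CH2CHO) and C7a–CH=C(OH)–(silyloxy bromocyclohexyl) | O=CC[C@]1(C)[C@@H](Br)CC[C@@](C)(O[Si](C)(C)C(C)(C)C)[C@H]1C=C(O)[C@@]2(O[Si](C)(C)C(C)(C)C)CC[C@H](Br)C(C)(C)C2 | intermediate
27 | [(1S,2R,3aS,4S,7R,7aS)-4-bromo-7-{[tert-butyl(dimethyl)silyl]oxy}-2-hydroxy-3a,7-dimethyloctahydro-1H-inden-1-yl][(1R,4S)-4-bromo-1-{[tert-butyl(dimethyl)silyl]oxy}-3,3-dimethylcyclohexyl]methanone | O=C([C@@H]1[C@H](O)C[C@]2(C)[C@@H](Br)CC[C@@](C)(O[Si](C)(C)C(C)(C)C)[C@@H]12)[C@@]1(O[Si](C)(C)C(C)(C)C)CC[C@H](Br)C(C)(C)C1 | intermediate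
28 | (R)-[(1S,2R,3aS,4S,7R,7aS)-4-bromo-7-{[tert-butyl(dimethyl)silyl]oxy}-2-hydroxy-3a,7-dimethyloctahydro-1H-inden-1-yl][(1R,4S)-4-bromo-1-{[tert-butyl(dimethyl)silyl]oxy}-3,3-dimethylcyclohexyl]methanol | O[C@H]([C@@H]1[C@H](O)C[C@]2(C)[C@@H](Br)CC[C@@](C)(O[Si](C)(C)C(C)(C)C)[C@@H]12)[C@@]1(O[Si](C)(C)C(C)(C)C)CC[C@H](Br)C(C)(C)C1 | intermediate
29 | mono-TES ether: C2 triethylsilyl ether of 28, all configurations unchanged | O[C@H]([C@@H]1[C@H](O[Si](CC)(CC)CC)C[C@]2(C)[C@@H](Br)CC[C@@](C)(O[Si](C)(C)C(C)(C)C)[C@@H]12)[C@@]1(O[Si](C)(C)C(C)(C)C)CC[C@H](Br)C(C)(C)C1 | intermediate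
30 | Ca-acetate of 29 (target carrying C2–OTES, C7–OTBS and C1′–OTBS) | CC(=O)O[C@H]([C@@H]1[C@H](O[Si](CC)(CC)CC)C[C@]2(C)[C@@H](Br)CC[C@@](C)(O[Si](C)(C)C(C)(C)C)[C@@H]12)[C@@]1(O[Si](C)(C)C(C)(C)C)CC[C@H](Br)C(C)(C)C1 | intermediate
31 | (R)-[(1S,2R,3aS,4S,7R,7aS)-4-bromo-2,7-dihydroxy-3a,7-dimethyloctahydro-1H-inden-1-yl][(1R,4S)-4-bromo-1-hydroxy-3,3-dimethylcyclohexyl]methyl acetate | CC(=O)O[C@H]([C@@H]1[C@H](O)C[C@]2(C)[C@@H](Br)CC[C@@](C)(O)[C@@H]12)[C@@]1(O)CC[C@H](Br)C(C)(C)C1 | target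

**Step count and risks**

Total step count: 21. Longest linear sequence: 15 steps (steps 7–21; the six-step branch to 8 joins at step 14).

The three steps most likely to fail:

1. Step 18. The iron enolate may be protonated by the alcohol solvent before it reaches the aldehyde, the enone may be reduced by direct hydrogen atom transfer, or chair control in the 6-exo addition may erode. The fallback separates the two ring closures and sets out from 24, where the aldehyde is still masked. The same HAT-initiated 6-exo cyclization (Fe(acac)3, PhSiH3, EtOH) should give the monocyclic ketone acetal F1, with the enolate simply protonated. LiBF4 in wet MeCN then frees the aldehyde to give keto aldehyde F2. A lithium-mediated aldol closure (LiHMDS, THF, −78 °C; the ketone enolizes only toward C1, the aldehyde α-carbon is neopentyl) returns to the route at 27.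

2. Step 10. Enantiofacial discrimination in bromonium formation may be low on an alkene without an aryl or heteroatom handle, and direct brominative opening of the cyclopropanol may compete. The fallback sets out from 13 and uses the uncatalyzed ring expansion with NBS, which should give 14 together with its enantiomer, ent-cyclobutanone F3. CBS reduction ((S)-Me-CBS, BH3·SMe2) delivers hydride to the same carbonyl face of both enantiomers and so converts them into diastereomeric alcohols, cyclobutanol F4 from 14 and cyclobutanol F5 from F3, which are separated by chromatography. Dess–Martin oxidation of F4 returns to the route at 14.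

3. Step 4. The tertiary alcohol may ionize without bromine participation and then suffer hydride shift or elimination, and the weakly nucleophilic alkyne may capture the cation too slowly. The fallback sets out from 4 and changes the terminator. Gold-catalyzed Markovnikov hydrochlorination of the terminal alkyne gives vinyl chloride bromohydrin F6. Its formic acid-mediated cyclization, terminated by the more nucleophilic chloro-olefin, followed by hydrolysis of the α-chloro cation, returns to the route at 5.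

Further compounds

F1 | step 18 | monocyclic ketone acetal: 6-exo cyclization product of 24 with C1H2 and the dimethyl acetal intact | COC(OC)C[C@]1(C)[C@@H](Br)CC[C@@](C)(O[Si](C)(C)C(C)(C)C)[C@H]1CC(=O)[C@@]2(O[Si](C)(C)C(C)(C)C)CC[C@H](Br)C(C)(C)C2
F2 | step 18 | keto aldehyde from acetal hydrolysis of F1 | O=CC[C@]1(C)[C@@H](Br)CC[C@@](C)(O[Si](C)(C)C(C)(C)C)[C@H]1CC(=O)[C@@]2(O[Si](C)(C)C(C)(C)C)CC[C@H](Br)C(C)(C)C2
F3 | step 10 | (2R)-2-[(1R)-1-bromo-4,4-dimethoxypentyl]-2-methylcyclobutan-1-one (ent-cyclobutanone) | O=C1CC[C@@]1(C)[C@H](Br)CCC(C)(OC)OC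
F4 | step 10 | (1R,2S)-2-[(1S)-1-bromo-4,4-dimethoxypentyl]-2-methylcyclobutan-1-ol | O[C@@H]1CC[C@]1(C)[C@@H](Br)CCC(C)(OC)OC
F5 | step 10 | (1R,2R)-2-[(1R)-1-bromo-4,4-dimethoxypentyl]-2-methylcyclobutan-1-ol | O[C@@H]1CC[C@@]1(C)[C@H](Br)CCC(C)(OC)OC
F6 | step 4 | (3S)-3-bromo-6-chloro-2-methylhept-6-en-2-ol | C=C(Cl)CC[C@H](Br)C(C)(C)O
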